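The data come from a simulation with made-up constants; scatter was added.

Left-handed product climbs in both earlier runs. Sunday's charged 0.11 M of solid reagent and Tuesday's 0.17 M, yet their last readings differ by 0.3 percentage points, about the scatter of 0.3 points, so I pool them.

common to all: left-handed substrate 0.10 M; right-handed substrate 0.10 M
- Sunday's: solid reagent 0.11 M; run made earlier
- Tuesday's: solid reagent 0.17 M; run made earlier
- flask: solid reagent 0.220 M; time 5.0 d

- Sunday's (time / d: left-handed product / %): 0.625: 0.2; 1.25: 1.0; 1.67: 1.5; 2.50: 2.6; 3.00: 3.2
- Tuesday's (time / d: left-handed product / %): 0.625: 0.7; 1.25: 0.7; 1.67: 1.8; 2.50: 2.4; 3.00: 3.5

(standard deviation of a reading: 0.3 percentage points)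

- how much left-handed product there is at 5.0 d, in percent of the left-handed substrate and right-handed substrate together charged
- concentration of coupling partner in solution at 5.0 d, in percent of saturation

- coupling partner is single-handed; left-handed substrate and right-handed substrate are mirror images of each other, charged as a racemate, each of them at the stated concentration
- solid, in amounts per volume of the solution: solid reagent
- the earlier runs were read with a standard deviation of 0.3 percentage points
- steps under discussion: coupling partner + left-handed substrate -> left-handed product; coupling partner + right-handed substrate -> right-handed product; left-handed substrate <-> achiral form; right-handed substrate <-> achiral form; achiral form -> waste; solid reagent <-> coupling partner; achiral form -> side product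
- at the start none of the solid reagent is in solution
- the handed part of coupling partner does not stay in what it makes, so the products of the two hands are mirror images too

My quantity is the steady gain, the fraction of the charge (both substrates together) that turns into left-handed product per day, read between the pooled readings at 1.25 d and 3.00 d: 0.0143 d⁻¹, a reading with their scatter. A constant rate integrates to a straight line, so I run it on from the pooled last reading to 5.0 d.

The ledger for the flask then opens. The substrates are the limiting reagent, since the solid reagent stands at 1.10 times the charge. Left-handed substrate is half of the charge. Of that, my line puts 6.21% of the charge in left-handed product at 5.0 d and leaves 43.8% in the unread entries. That estimate of left-handed product costs 5.64% of the solid reagent charged to the flask. The runs read no coupling partner, so I give no figure for saturation.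

The forecast says 5.5% (4.7% to 6.2%) and 95% of saturation (80% to 100%), on the ground that “the solution fills quickly to saturation”. My product figure is higher.

The flask gives 6.33% of left-handed product, 0.12 points above my line, and 27.7% of saturation, 67 points below the forecast.

    coupling partner + left-handed substrate → left-handed product (k = 0.120 M⁻¹ h⁻¹)
    coupling partner + right-handed substrate → right-handed product (k = 0.0520 M⁻¹ h⁻¹)
    left-handed substrate ⇌ achiral form (K = 0.150, k = 0.0180 h⁻¹)
    right-handed substrate ⇌ achiral form (K = 0.150, k = 0.0180 h⁻¹)
    achiral form → waste (k = 0.0110 h⁻¹)
    solid reagent ⇌ coupling partner, rate k6*(cs6 - [coupling partner]) while solid is left; crystals form when [coupling partner] > cs6 (solubility = 0.0590 M, k = 0.00600 h⁻¹)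
    achiral form → side product (k = 0.00640 h⁻¹)

For the neighbour charged with 0.37 M of solid reagent I take the same steady gain, so my line again says 6.21%, now costing 3.36% of the solid reagent charged to it. At 5.0 d the neighbour gives 6.33% of left-handed product, with 36.0% of the charge still left-handed substrate, and 90.6% of its charged solid reagent is still undissolved.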